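**Retrosynthetic overview**
1. 18 ⇐ 16 (last step, one pot): face-selective epoxidation of the C7=C8 olefin, then transannular epoxide–olefin closure (C19→C7, water capture at C11). The six- and seven-membered rings of the bicyclo[4.3.1]decane form together and C7, C8 and C11 are set at once; a 7Z (not 7E) ring olefin is needed for the equatorial C8–OH of the target.
2. 16 ⇐ 12 + 15: crossed aldol condensation builds C4=C12 of the dienal side chain.
3. 12 ⇐ 10 (lactone → diol → 1,5-dialdehyde); 10 ⇐ 9 by Z-selective ring-closing metathesis (C7=C8) on a trans-lactone template.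
4. 9 ⇐ 5 + 4 + 3: one-pot asymmetric conjugate addition / enolate alkenylation sets C4a and C11a.
5. Ring order: δ-lactone template (bought) → nine-membered carbocycle (RCM) → lactone opened → six- and seven-membered rings by the transannular step.

Assumption: atoms are labelled with xenicane numbering (C1, C3, C4, C4a, C5–C11, C11a, C12–C19), and the presumed biosynthesis is taken as transannular C19→C7 closure of a C7/C8-oxidized xenicane 1,3-dialdehyde with water capture at C11.

**Step 1**
Reactants: 1 allylmagnesium bromide; 2 2,3-dibromopropene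
Product: 3 2-bromohexa-1,5-diene
Conditions: Et2O, 0 °C to rt
Reagents that add atoms: none
Why: Uncatalysed Grignard allylic substitution (allyl–allyl coupling) displaces only the allylic C–Br bond of 2, the vinylic bromide being inert, and no stereocentre is formed.

**Step 2**
Reactants: 4 4-bromo-2-methylbut-1-ene; 5 5,6-dihydro-2H-pyran-2-one; 3 2-bromohexa-1,5-diene
Product: 9 (3R,4R)-3-(hexa-1,5-dien-2-yl)-4-(3-methylbut-3-en-1-yl)oxan-2-one, via Grignard reagent 6 (not isolated), via magnesium enolate 7 (not isolated), via zinc enolate 8 (not isolated)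
Conditions: Mg, THF, rt (gives 6); added slowly to 5, CuBr·SMe2 (5 mol%), (S,Rp)-Josiphos (6 mol%; its antipode if the facial sense proves opposite), t-BuOMe, −78 °C; ZnCl2 (1.2 equiv, THF), −78 → 0 °C; then 3 (1.5 equiv), Pd(dba)2 (5 mol%), P(t-Bu)3 (5 mol%), rt
Reagents that add atoms: none
Why: Proposed new method: ligand-controlled copper-catalysed asymmetric conjugate addition of the Grignard reagent sets C4 (R, = C4a) and leaves a regiodefined magnesium enolate, which after Mg→Zn exchange couples with the vinyl bromide at zerovalent palladium (oxidative addition, transmetalation, reductive elimination) on the face anti to the new C4 substituent to give the trans (3R, = C11a) lactone with the C11 methylene already in place, the closest known reaction types being copper/ferrocenyl-diphosphine Grignard conjugate addition to unsaturated lactones with enolate trapping and Negishi-type palladium-catalysed α-alkenylation of Reformatsky (zinc) ester enolates.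

**Step 3**
Reactants: 9 (3R,4R)-3-(hexa-1,5-dien-2-yl)-4-(3-methylbut-3-en-1-yl)oxan-2-one
Product: 10 (4aR,7Z,11aR)-7-methyl-11-methylidene-4,4a,5,6,9,10,11,11a-octahydrocyclonona[c]pyran-1(3H)-one
Conditions: second-generation Hoveyda–Grubbs catalyst (10 mol%), 1,4-benzoquinone (20 mol%), toluene (1 mM), 90 °C
Reagents that add atoms: none
Why: Ring-closing metathesis between the monosubstituted C8 vinyl and the C7 isopropenyl group, templated by the trans-diequatorial lactone substituents, closes the nine-membered ring with the trisubstituted olefin strongly favoured as Z, while the C11 methylene cannot compete (it could only give a cyclobutene or a tetrasubstituted olefin).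

**Step 4**
Reactants: 10 (4aR,7Z,11aR)-7-methyl-11-methylidene-4,4a,5,6,9,10,11,11a-octahydrocyclonona[c]pyran-1(3H)-one
Product: 11 2-[(1R,4Z,9R)-9-(hydroxymethyl)-4-methyl-8-methylidenecyclonon-4-en-1-yl]ethan-1-ol
Conditions: LiAlH4, THF, 0 °C
Reagents that add atoms: none
Why: Hydride reduction of the lactone gives the 1,5-diol without touching the olefins or the C4a/C11a stereocentres.

**Step 5**
Reactants: 11 2-[(1R,4Z,9R)-9-(hydroxymethyl)-4-methyl-8-methylidenecyclonon-4-en-1-yl]ethan-1-ol
Product: 12 (1R,2R,5Z)-5-methyl-9-methylidene-2-(2-oxoethyl)cyclonon-5-ene-1-carbaldehyde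
Conditions: (COCl)2, DMSO, CH2Cl2, −78 °C; Et3N, −78 → −30 °C; cold pH 7 buffer quench; used crude
Reagents that add atoms: none
Why: Swern oxidation converts both primary alcohols into alkoxysulfonium salts before base is added, so the 1,5-dialdehyde forms without lactol over-oxidation, and the cold work-up protects the epimerizable β,γ-unsaturated C11a aldehyde.

**Step 6**
Reactants: 13 2-methylbut-3-en-2-ol; 14 (E)-but-2-enal
Product: 15 (E)-4-hydroxy-4-methylpent-2-enal
Conditions: second-generation Hoveyda–Grubbs catalyst (2 mol%), 14 (3 equiv), CH2Cl2, 40 °C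
Reagents that add atoms: none
Why: Olefin cross-metathesis between a hindered tertiary allylic alcohol and an electron-poor enal is selective for the cross product and gives the thermodynamically favoured E-enal.

**Step 7**
Reactants: 12 (1R,2R,5Z)-5-methyl-9-methylidene-2-(2-oxoethyl)cyclonon-5-ene-1-carbaldehyde; 15 (E)-4-hydroxy-4-methylpent-2-enal
Product: 16 (1R,2S,5Z)-2-[(2E,4E)-6-hydroxy-6-methyl-1-oxohepta-2,4-dien-2-yl]-5-methyl-9-methylidenecyclonon-5-ene-1-carbaldehyde
Conditions: pyrrolidine (20 mol%), PhCO2H (20 mol%), 15 (3 equiv), CH2Cl2, 0 °C, slow addition of 12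
Reagents that add atoms: none
Why: Amine-catalysed (enamine/iminium, Mannich-type) crossed aldol condensation, in which only the unbranched C4 methylene aldehyde forms an enamine quickly, 15 cannot enolize and its β-carbon is shielded by the CMe2OH group so that 1,2-addition and loss of water follow, giving the (E)-2-substituted dienal under thermodynamic control.

**Step 8**
Reactants: 16 (1R,2S,5Z)-2-[(2E,4E)-6-hydroxy-6-methyl-1-oxohepta-2,4-dien-2-yl]-5-methyl-9-methylidenecyclonon-5-ene-1-carbaldehyde
Product: 18 target, via epoxide 17 (not isolated)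
Conditions: DMDO (1.05 equiv), acetone, −40 °C; then H2O, TsOH·H2O (5 mol%), −20 → 0 °C
Reagents that add atoms: dimethyldioxirane CC1(C)OO1; water O
Why: The electrophilic dioxirane epoxidizes only the electron-rich trisubstituted Z-olefin, on the exposed face syn to the C11a formyl group (the C11 methylene is folded under the other face in the conformer that keeps the C4a branch pseudo-equatorial), and protonation then triggers the transannular epoxide–olefin (cation–olefin) cyclization in which C19 opens the oxirane at tertiary C7 with inversion through a chair-like six-membered transition state and water caps the bridgehead C11 cation from outside, setting C7 (S), C8 (R, retained from the cis-epoxide, equatorial OH; a 7E olefin would give the C8 epimer) and C11 (R) in one operation, as in the acid-mediated conversion of caryophyllene oxide into caryolane-1,9-diol.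

**Compound list**
1 | allylmagnesium bromide | C=CC[Mg]Br | starting material
2 | 2,3-dibromopropene | C=C(Br)CBr | starting material
3 | 2-bromohexa-1,5-diene | C=C(Br)CCC=C | intermediate
4 | 4-bromo-2-methylbut-1-ene | C=C(C)CCBr | starting material
5 | 5,6-dihydro-2H-pyran-2-one | O=C1C=CCCO1 | starting material
6 | (3-methylbut-3-en-1-yl)magnesium bromide | C=C(C)CC[Mg]Br | intermediate
7 | [(4R)-4-(3-methylbut-3-en-1-yl)-5,6-dihydro-4H-pyran-2-yl]oxymagnesium bromide | C=C(C)CC[C@@H]1CCOC(O[Mg]Br)=C1 | intermediate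
8 | [(4R)-4-(3-methylbut-3-en-1-yl)-5,6-dihydro-4H-pyran-2-yl]oxyzinc chloride | C=C(C)CC[C@@H]1CCOC(O[Zn]Cl)=C1 | intermediate
9 | (3R,4R)-3-(hexa-1,5-dien-2-yl)-4-(3-methylbut-3-en-1-yl)oxan-2-one (trans) | O=C1OCC[C@@H](CCC(C)=C)[C@@H]1C(=C)CCC=C | intermediate
10 | (4aR,7Z,11aR)-7-methyl-11-methylidene-4,4a,5,6,9,10,11,11a-octahydrocyclonona[c]pyran-1(3H)-one (trans-fused δ-lactone on a Z-cyclononene) | O=C1OCC[C@H]2CC/C(C)=C\CCC(=C)[C@H]12 | intermediate
11 | 2-[(1R,4Z,9R)-9-(hydroxymethyl)-4-methyl-8-methylidenecyclonon-4-en-1-yl]ethan-1-ol | OCC[C@H]1CC/C(C)=C\CCC(=C)[C@@H]1CO | intermediate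
12 | (1R,2R,5Z)-5-methyl-9-methylidene-2-(2-oxoethyl)cyclonon-5-ene-1-carbaldehyde | O=CC[C@H]1CC/C(C)=C\CCC(=C)[C@@H]1C=O | intermediate
13 | 2-methylbut-3-en-2-ol | C=CC(C)(C)O | starting material
14 | (E)-but-2-enal | C/C=C/C=O | starting material
15 | (E)-4-hydroxy-4-methylpent-2-enal | CC(C)(O)/C=C/C=O | intermediate
16 | (1R,2S,5Z)-2-[(2E,4E)-6-hydroxy-6-methyl-1-oxohepta-2,4-dien-2-yl]-5-methyl-9-methylidenecyclonon-5-ene-1-carbaldehyde | CC(C)(O)/C=C/C=C(/C=O)[C@H]1CC/C(C)=C\CCC(=C)[C@@H]1C=O | intermediate
17 | (4aS,7S,8R,11aR)-7,8-epoxide of 16 (cis-oxirane on the olefin face syn to the C11a formyl group; xenicane numbering) | CC(C)(O)/C=C/C=C(/C=O)[C@H]1CC[C@]2(C)O[C@@H]2CCC(=C)[C@@H]1C=O | intermediate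
18 | target, (4aS,7S,8R,11R,11aR) in xenicane numbering | CC(C)(O)/C=C/C=C(/C=O)[C@H]1CC[C@@]2(C)C[C@](O)(CC[C@H]2O)[C@@H]1C=O | target

**Step count**
Total steps: 8. Longest linear sequence: 7 (steps 1, 2, 3, 4, 5, 7, 8).

**Three steps most likely to fail**

Step 8 (epoxidation face, elimination of the C11 cation to a bridgehead enal, survival of the dienal and the C11a aldehyde). The fallback sets out from 11 and comes back at 18. Diol 11 is epoxidized under reagent control (Shi conditions: fructose-derived ketone enantiomer matched to the 7S,8R oxirane, KHSO5, K2CO3 buffer, MeCN/H2O, 0 °C) to give (4aR,7S,8R,11aR)-7,8-epoxy diol F7. Swern oxidation gives the (4aR,7S,8R,11aR)-epoxy dialdehyde F8. TsOH·H2O in wet acetone then closes it, before the acid-sensitive side chain exists, to the bicyclic (4aR,7S,8R,11R,11aR)-8,11-dihydroxy dialdehyde F9. The pyrrolidine/PhCO2H condensation with 15 is run last and gives 18.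

Step 7 (isomerization or epimerization of the β,γ-unsaturated C11a aldehyde under amine catalysis, self-condensation). The fallback sets out from 11 and comes back at 16. TEMPO/PhI(OAc)2 oxidizes the less hindered C3 carbinol first and carries the lactol on to the isomeric lactone (4aR,7Z,11aR)-7-methyl-11-methylidene-octahydrocyclonona[c]pyran-3-one F3 (any 10 formed is reduced back to 11). LDA at −78 °C followed by the lithium alkoxide of 15 gives the C4 aldol adduct (4aS,11aR)-4-(1,4-dihydroxy-4-methylpent-2-enyl) lactone F4. MsCl/Et3N then DBU eliminates the secondary allylic carbinol to the (4E)-4-[(2E)-4-hydroxy-4-methylpent-2-enylidene] lactone F5. i-Bu2AlH reduction gives the (4aS,11aR)-dienyl 1,5-diol F6, and Swern oxidation of both primary alcohols returns to 16.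

Step 2 (one-pot enolate alkenylation: proton transfer to the product, migration of the new β,γ-olefin into conjugation, Kumada-type consumption of 3). The fallback sets out from 5 (with Grignard 6) and comes back at 9. The same copper-catalysed conjugate addition is run, but the magnesium enolate is trapped with pent-4-enal to give the aldol lactone (3R,4R)-3-(1-hydroxypent-4-en-1-yl)-4-(3-methylbut-3-en-1-yl)oxan-2-one F1. Dess–Martin oxidation gives the β-keto lactone (3R,4R)-4-(3-methylbut-3-en-1-yl)-3-(pent-4-enoyl)oxan-2-one F2. Non-basic Takai–Lombardo methylenation (Zn, CH2Br2, TiCl4, THF/CH2Cl2, 0 °C) converts the ketone into the C11 methylene and returns to 9.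

**Further compounds**
F1 | step 2 | (3R,4R)-3-(1-hydroxypent-4-en-1-yl)-4-(3-methylbut-3-en-1-yl)oxan-2-one (carbinol epimers) | O=C1OCC[C@@H](CCC(C)=C)[C@@H]1C(O)CCC=C
F2 | step 2 | (3R,4R)-4-(3-methylbut-3-en-1-yl)-3-(pent-4-enoyl)oxan-2-one | O=C1OCC[C@@H](CCC(C)=C)[C@@H]1C(=O)CCC=C
F3 | step 7 | (4aR,7Z,11aR)-7-methyl-11-methylidene-octahydrocyclonona[c]pyran-3-one (C3 carbonyl, C1 is OCH2) | O=C1C[C@H]2CC/C(C)=C\CCC(=C)[C@@H]2CO1
F4 | step 7 | (4aS,7Z,11aR)-4-[(2E)-1,4-dihydroxy-4-methylpent-2-en-1-yl]-7-methyl-11-methylidene-octahydrocyclonona[c]pyran-3-one (C4 and carbinol epimers) | O=C1OC[C@H]2C(=C)CC/C=C(C)\CC[C@@H]2C1C(O)/C=C/C(C)(C)O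
F5 | step 7 | (4E,4aS,7Z,11aR)-4-[(2E)-4-hydroxy-4-methylpent-2-en-1-ylidene]-7-methyl-11-methylidene-octahydrocyclonona[c]pyran-3-one | O=C1OC[C@H]2C(=C)CC/C=C(C)\CC[C@@H]2/C1=C\C=C\C(C)(C)O
F6 | step 7 | (2E,4E)-2-[(1S,4Z,9R)-9-(hydroxymethyl)-4-methyl-8-methylidenecyclonon-4-en-1-yl]-6-methylhepta-2,4-diene-1,6-diol | OC/C(=C/C=C/C(C)(C)O)[C@H]1CC/C(C)=C\CCC(=C)[C@@H]1CO
F7 | step 8 | (4aR,7S,8R,11aR)-7,8-epoxide of diol 11 | OCC[C@H]1CC[C@]2(C)O[C@@H]2CCC(=C)[C@@H]1CO
F8 | step 8 | (4aR,7S,8R,11aR)-7,8-epoxide of dialdehyde 12 | O=CC[C@H]1CC[C@]2(C)O[C@@H]2CCC(=C)[C@@H]1C=O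
F9 | step 8 | (4aR,7S,8R,11R,11aR)-8,11-dihydroxy-7-methyl-4a-(2-oxoethyl)bicyclo[4.3.1]decane-11a-carbaldehyde (xenicane numbering; the core of 18 with CH2CHO at C4a) | O=CC[C@H]1CC[C@@]2(C)C[C@](O)(CC[C@H]2O)[C@@H]1C=O
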